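Violacene is traced back to a bridged bromolactone. With the ring numbered C1 = C(CH3)(chlorovinyl), C3 = C(Cl)(C8H2Br), C4 and C6 = CHCl, the C3–Cl bond lies cis-1,3 (diaxial) to the C1 carbon substituent on the cyclohexane ring, and C8 carries bromine. A carboxyl group on C1 can therefore add, together with Br+, across an exocyclic C3=C8 alkene: one bromolactonization sets the C3 stereocentre, places Br on C8 and closes a 6-oxabicyclo[3.2.1]octan-7-one. The precursor is enantiopure 2,4-dichloro-1-methyl-5-methylidenecyclohexane-1-carboxylic acid with both ring chlorides in place. The lactone oxygen is then exchanged for chloride with retention, and the carbonyl carbon becomes the (E)-chlorovinyl group.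

Key step: step 12

Assumption: the amine enantiomer is taken to be the one that gives the less soluble salt with the (1R,2R)-acid in step 6; racemic compounds 9 to 12 are written as the enantiomer that is carried on.

Step 1
Reactants: 1 1,4-dioxaspiro[4.5]decan-7-one
Product: 3 1,4-dioxaspiro[4.5]dec-7-en-7-yl trifluoromethanesulfonate, via lithium enolate 2 (not isolated)
Conditions: LiN(i-Pr)2, THF, −78 °C; then PhNTf2, −78 → 0 °C
Reagents that add atoms: N-phenylbis(trifluoromethanesulfonimide), O=S(=O)(N(c1ccccc1)S(=O)(=O)C(F)(F)F)C(F)(F)F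
Why: Kinetic deprotonation by the hindered amide base should remove the C8 proton remote from the ketal (the C6 protons are shielded by the spiro centre), and O-sulfonylation of the enolate gives the less substituted enol triflate (enol triflate formation).

Step 2
Reactants: 3 1,4-dioxaspiro[4.5]dec-7-en-7-yl trifluoromethanesulfonate; 4 carbon monoxide
Product: 5 methyl 1,4-dioxaspiro[4.5]dec-7-ene-7-carboxylate
Conditions: CO (1 atm), Pd(OAc)2 (cat.), PPh3, Et3N, MeOH/DMF, 60 °C
Reagents that add atoms: carbon monoxide (4), [C-]#[O+]; methanol, CO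
Why: Oxidative addition of zerovalent palladium to the enol triflate, CO insertion and methanolysis of the acylpalladium species should give the conjugated ester without moving the double bond (palladium-catalysed alkoxycarbonylation).

Step 3
Reactants: 5 methyl 1,4-dioxaspiro[4.5]dec-7-ene-7-carboxylate; 6 methylmagnesium bromide
Product: 8 2-(1,4-dioxaspiro[4.5]dec-7-en-7-yl)propan-2-ol, via methyl ketone 7 (not isolated)
Conditions: MeMgBr (2.5 equiv), THF, −20 → 0 °C; aq. NH4Cl
Reagents that add atoms: methylmagnesium bromide (6), C[Mg]Br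
Why: Two successive 1,2-additions of the Grignard reagent to the ester, by way of the enone, should give the tertiary allylic alcohol (Grignard addition).

Step 4
Reactants: 8 2-(1,4-dioxaspiro[4.5]dec-7-en-7-yl)propan-2-ol
Product: 9 rac-1-[(7R,8R)-8-chloro-7-methyl-1,4-dioxaspiro[4.5]decan-7-yl]ethan-1-one
Conditions: NCS, (CF3)2CHOH/CH2Cl2, 0 °C
Reagents that add atoms: N-chlorosuccinimide, O=C1CCC(=O)N1Cl
Why: Electrophilic chlorine adds to the less substituted alkene carbon C8 and the developing tertiary cation at C7 is quenched by a 1,2-methyl shift from the carbinol carbon, which must occur anti to the chloronium bridge, so chlorine should end up trans to the migrated methyl and cis to the new acetyl group, both stereocentres being set together in racemic form (halogen-induced semipinacol rearrangement of a tertiary allylic alcohol).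

Step 5
Reactants: 9 rac-1-[(7R,8R)-8-chloro-7-methyl-1,4-dioxaspiro[4.5]decan-7-yl]ethan-1-one
Product: 12 rac-(1R,2R)-2-chloro-1-methyl-5-oxocyclohexane-1-carboxylic acid, via tribromomethyl ketone 10 (not isolated), via ketal acid 11 (not isolated)
Conditions: Br2, NaOH, H2O/1,4-dioxane, 0 °C → rt; Na2SO3; then 3 M HCl, rt
Reagents that add atoms: sodium hydroxide, [Na+].[OH-]; water, O
Why: Exhaustive bromination of the only enolisable position (the acetyl methyl, since the ring ketone is still masked and C7 is quaternary) and hydroxide cleavage of the tribromomethyl ketone give the carboxylate, whose cis β-chlorine can neither close a β-lactone nor fragment, and acidification after the reductive quench removes the ketal (haloform reaction followed by acetal hydrolysis).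

Step 6
Reactants: 12 rac-(1R,2R)-2-chloro-1-methyl-5-oxocyclohexane-1-carboxylic acid; 13 1-phenylethan-1-amine
Product: 14 1-phenylethan-1-aminium (1R,2R)-2-chloro-1-methyl-5-oxocyclohexane-1-carboxylate
Conditions: 13 (1.0 equiv) as the single enantiomer that crystallizes with the (1R,2R)-acid, EtOAc/EtOH, 60 → 5 °C; recrystallization of the precipitate
Reagents that add atoms: 1-phenylethan-1-amine (13), CC(N)c1ccccc1
Why: Because step 4 creates both stereocentres from an achiral alkene, the absolute configuration is introduced here, where the two diastereomeric ammonium carboxylates differ in solubility and the less soluble one is purified by recrystallization (classical resolution through diastereomeric salts).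

Step 7
Reactants: 14 1-phenylethan-1-aminium (1R,2R)-2-chloro-1-methyl-5-oxocyclohexane-1-carboxylate
Product: 16 tert-butyl (1R,2R)-2-chloro-1-methyl-5-oxocyclohexane-1-carboxylate, via free acid 15 (not isolated)
Conditions: 1 M HCl/EtOAc partition, 0 °C; then t-BuOC(=NH)CCl3, BF3·OEt2 (cat.), CH2Cl2/cyclohexane, rt
Reagents that add atoms: tert-butyl 2,2,2-trichloroacetimidate, CC(C)(C)OC(=N)C(Cl)(Cl)Cl
Why: The acid freed by the partition is O-alkylated by the tert-butyl cation equivalent released from the imidate under Lewis acid catalysis, a process that does not depend on access to the hindered quaternary carboxyl carbon and leaves both stereocentres untouched (trichloroacetimidate esterification).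

Step 8
Reactants: 16 tert-butyl (1R,2R)-2-chloro-1-methyl-5-oxocyclohexane-1-carboxylate
Product: 19 tert-butyl (1R,2R,4R)-2-chloro-1-methyl-5-oxo-4-[(triethylsilyl)oxy]cyclohexane-1-carboxylate, via sodium enolate 17 (not isolated), via sodium alkoxide 18 (not isolated)
Conditions: NaN(SiMe3)2, THF, −78 °C; 3-phenyl-2-(phenylsulfonyl)oxaziridine, −78 °C; then Et3SiCl, −78 → 0 °C
Reagents that add atoms: 3-phenyl-2-(phenylsulfonyl)oxaziridine, O=S(=O)(c1ccccc1)N1OC1c1ccccc1; chlorotriethylsilane, CC[Si](Cl)(CC)CC
Why: The amide base should remove the C4 proton remote from the quaternary carbon, and the oxaziridine oxygen is transferred axially to the enolate face opposite the C2 chlorine (axial attack on the other half-chair is blocked by a syn-axial chlorine), giving the 4R alkoxide, which is capped in the same flask as its silyl ether (Davis enolate hydroxylation).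

Step 9
Reactants: 19 tert-butyl (1R,2R,4R)-2-chloro-1-methyl-5-oxo-4-[(triethylsilyl)oxy]cyclohexane-1-carboxylate; 20 methyltriphenylphosphonium bromide
Product: 22 tert-butyl (1R,2R,4R)-2-chloro-4-hydroxy-1-methyl-5-methylidenecyclohexane-1-carboxylate, via silyl ether 21 (not isolated)
Conditions: Ph3PCH3Br, KOt-Bu, THF, 0 °C → rt; then 1 M HCl, THF, rt
Reagents that add atoms: methyltriphenylphosphonium bromide (20), C[P+](c1ccccc1)(c1ccccc1)c1ccccc1.[Br-]
Why: The non-stabilised ylide should methylenate the ring ketone without touching the tert-butyl ester or the silyl ether and without disturbing C4, and dilute acid then frees the axial allylic alcohol (Wittig olefination followed by silyl ether hydrolysis).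

Step 10
Reactants: 22 tert-butyl (1R,2R,4R)-2-chloro-4-hydroxy-1-methyl-5-methylidenecyclohexane-1-carboxylate
Product: 23 tert-butyl (1R,2R,4S)-2,4-dichloro-1-methyl-5-methylidenecyclohexane-1-carboxylate
Conditions: PPh3, Cl3CCOCCl3, CH2Cl2, −20 → 0 °C
Reagents that add atoms: hexachloroacetone, ClC(Cl)(Cl)C(=O)C(Cl)(Cl)Cl
Why: The alkoxyphosphonium ion of the allylic alcohol is displaced by chloride at C4 in an SN2 process, with a reagent pair known to chlorinate secondary allylic alcohols with inversion and without allylic transposition, which should turn the axial 4R alcohol into the equatorial 4S chloride cis to the C2 chlorine (Appel-type chlorination).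

Step 11
Reactants: 23 tert-butyl (1R,2R,4S)-2,4-dichloro-1-methyl-5-methylidenecyclohexane-1-carboxylate
Product: 25 (1R,2R,4S)-2,4-dichloro-1-methyl-5-methylidenecyclohexane-1-carboxylic acid, via trimethylsilyl ester 24 (not isolated)
Conditions: Me3SiOTf, 2,6-lutidine, CH2Cl2, 0 °C; aq. KH2PO4
Reagents that add atoms: none
Why: Silylation of the ester carbonyl releases the tert-butyl group as isobutene under buffered, non-protic conditions, so the 1,1-disubstituted alkene is not protonated towards a bromine-free lactone, and aqueous work-up hydrolyses the silyl ester (silyl triflate mediated tert-butyl ester cleavage).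

Step 12
Reactants: 25 (1R,2R,4S)-2,4-dichloro-1-methyl-5-methylidenecyclohexane-1-carboxylic acid
Product: 26 (1R,2R,4S,5R)-5-(bromomethyl)-2,4-dichloro-1-methyl-6-oxabicyclo[3.2.1]octan-7-one
Conditions: NBS, MeCN, 0 °C → rt, dark
Reagents that add atoms: N-bromosuccinimide, O=C1CCC(=O)N1Br
Why: NBS transfers Br+ reversibly to the 1,1-disubstituted C5=CH2 alkene, and only the bromonium ion with bromine on the face away from the carboxyl can be opened by the carboxyl oxygen at the tertiary carbon C5, after which loss of the proton to succinimide gives the lactone. The closest known reaction type is the halolactonization of γ,δ-unsaturated acids, as in the bromolactonization of cyclohex-3-ene-1-carboxylic acids to 6-oxabicyclo[3.2.1]octan-7-ones. The γ-lactone ring closes in the 5-exo mode, the 6-endo alternative being anti-Markovnikov. The new stereocentre, C5 of the lactone, is controlled by the tether: the C1 carboxyl, axial in the chair that keeps both chlorides equatorial, reaches only the syn face, so oxygen is cis to the C1 carbonyl carbon and bromine adds anti. The step needs Markovnikov regioselectivity (O to the ring carbon, Br to CH2) and chemoselectivity over the allylic chloride, and the tertiary cation character, the five-membered transition state and the absence of any other nucleophile should secure both.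

Step 13
Reactants: 26 (1R,2R,4S,5R)-5-(bromomethyl)-2,4-dichloro-1-methyl-6-oxabicyclo[3.2.1]octan-7-one
Product: 28 (1S,2R,4S,5R)-5-(bromomethyl)-2,4,5-trichloro-1-methylcyclohexane-1-carbonyl chloride, via chlorozinc carboxylate 27 (not isolated)
Conditions: SOCl2 (neat), ZnCl2 (cat.), 55 °C; evaporation
Reagents that add atoms: thionyl chloride, ClS(Cl)=O
Why: ZnCl2-assisted heterolysis of the tertiary C5–O6 bond is helped by the bromine of the bromomethyl group attacking antiperiplanar to the leaving carboxylate, chloride then opens the bromonium ion at the tertiary carbon from the face the oxygen has left (two inversions, net retention, which should also be the more stable epimer, with the small chlorine axial and the bromomethyl group equatorial), and SOCl2 traps the carboxylate as the acyl chloride so that the lactone cannot re-close (ring-opening chlorination of a γ-lactone with SOCl2 and ZnCl2, with neighbouring-bromine participation).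

Step 14
Reactants: 28 (1S,2R,4S,5R)-5-(bromomethyl)-2,4,5-trichloro-1-methylcyclohexane-1-carbonyl chloride
Product: 29 (1R,2R,4S,5R)-5-(bromomethyl)-2,4,5-trichloro-1-methylcyclohexane-1-carbaldehyde
Conditions: LiAlH(Ot-Bu)3 (1.1 equiv), THF, −78 °C
Reagents that add atoms: none
Why: The hindered, attenuated hydride should reduce the acyl chloride only to the aldehyde stage at low temperature and does not attack alkyl halides (acyl chloride reduction with LiAlH(Ot-Bu)3).

Step 15
Reactants: 29 (1R,2R,4S,5R)-5-(bromomethyl)-2,4,5-trichloro-1-methylcyclohexane-1-carbaldehyde; 30 chloroform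
Product: 31 (1R,2S,4R,5R)-1-(bromomethyl)-1,2,4-trichloro-5-[(E)-2-chloroethenyl]-5-methylcyclohexane (violacene)
Conditions: CrCl2 (6 equiv), CHCl3 (2 equiv), THF, 65 °C
Reagents that add atoms: chloroform (30), ClC(Cl)Cl
Why: The geminal dichromium carbenoid formed from CHCl3 and divalent chromium adds to the non-enolisable aldehyde and eliminates to the (E)-chloroalkene (Takai olefination).

Compound list
1 | 1,4-dioxaspiro[4.5]decan-7-one | O=C1CCCC2(C1)OCCO2 | starting material
2 | lithium 1,4-dioxaspiro[4.5]dec-7-en-7-olate | [Li]OC1=CCCC2(C1)OCCO2 | intermediate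
3 | 1,4-dioxaspiro[4.5]dec-7-en-7-yl trifluoromethanesulfonate | O=S(=O)(OC1=CCCC2(C1)OCCO2)C(F)(F)F | intermediate
4 | carbon monoxide | [C-]#[O+] | starting material
5 | methyl 1,4-dioxaspiro[4.5]dec-7-ene-7-carboxylate | COC(=O)C1=CCCC2(C1)OCCO2 | intermediate
6 | methylmagnesium bromide | C[Mg]Br | starting material
7 | 1-(1,4-dioxaspiro[4.5]dec-7-en-7-yl)ethan-1-one | CC(=O)C1=CCCC2(C1)OCCO2 | intermediate
8 | 2-(1,4-dioxaspiro[4.5]dec-7-en-7-yl)propan-2-ol | CC(C)(O)C1=CCCC2(C1)OCCO2 | intermediate
9 | rac-1-[(7R,8R)-8-chloro-7-methyl-1,4-dioxaspiro[4.5]decan-7-yl]ethan-1-one | C[C@]1(C(C)=O)CC2(OCCO2)CC[C@H]1Cl | intermediate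
10 | rac-2,2,2-tribromo-1-[(7R,8R)-8-chloro-7-methyl-1,4-dioxaspiro[4.5]decan-7-yl]ethan-1-one | C[C@]1(C(=O)C(Br)(Br)Br)CC2(OCCO2)CC[C@H]1Cl | intermediate
11 | rac-(7R,8R)-8-chloro-7-methyl-1,4-dioxaspiro[4.5]decane-7-carboxylic acid | C[C@]1(C(=O)O)CC2(OCCO2)CC[C@H]1Cl | intermediate
12 | rac-(1R,2R)-2-chloro-1-methyl-5-oxocyclohexane-1-carboxylic acid | C[C@]1(C(=O)O)CC(=O)CC[C@H]1Cl | intermediate
13 | 1-phenylethan-1-amine (single enantiomer, written without its configuration throughout, including in salt 14) | CC(N)c1ccccc1 | starting material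
14 | 1-phenylethan-1-aminium (1R,2R)-2-chloro-1-methyl-5-oxocyclohexane-1-carboxylate | C[C@]1(C(=O)[O-])CC(=O)CC[C@H]1Cl.CC([NH3+])c1ccccc1 | intermediate
15 | (1R,2R)-2-chloro-1-methyl-5-oxocyclohexane-1-carboxylic acid (single enantiomer) | C[C@]1(C(=O)O)CC(=O)CC[C@H]1Cl | intermediate
16 | tert-butyl (1R,2R)-2-chloro-1-methyl-5-oxocyclohexane-1-carboxylate | C[C@]1(C(=O)OC(C)(C)C)CC(=O)CC[C@H]1Cl | intermediate
17 | sodium enolate of 16 (sodium (4R,5R)-5-(tert-butoxycarbonyl)-4-chloro-5-methylcyclohex-1-en-1-olate) | C[C@]1(C(=O)OC(C)(C)C)CC(O[Na])=CC[C@H]1Cl | intermediate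
18 | sodium (1R,4R,5R)-4-(tert-butoxycarbonyl)-5-chloro-4-methyl-2-oxocyclohexan-1-olate | C[C@]1(C(=O)OC(C)(C)C)CC(=O)[C@H](O[Na])C[C@H]1Cl | intermediate
19 | tert-butyl (1R,2R,4R)-2-chloro-1-methyl-5-oxo-4-[(triethylsilyl)oxy]cyclohexane-1-carboxylate | C[C@]1(C(=O)OC(C)(C)C)CC(=O)[C@H](O[Si](CC)(CC)CC)C[C@H]1Cl | intermediate
20 | methyltriphenylphosphonium bromide | C[P+](c1ccccc1)(c1ccccc1)c1ccccc1.[Br-] | starting material
21 | tert-butyl (1R,2R,4R)-2-chloro-1-methyl-5-methylidene-4-[(triethylsilyl)oxy]cyclohexane-1-carboxylate | C[C@]1(C(=O)OC(C)(C)C)CC(=C)[C@H](O[Si](CC)(CC)CC)C[C@H]1Cl | intermediate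
22 | tert-butyl (1R,2R,4R)-2-chloro-4-hydroxy-1-methyl-5-methylidenecyclohexane-1-carboxylate | C[C@]1(C(=O)OC(C)(C)C)CC(=C)[C@H](O)C[C@H]1Cl | intermediate
23 | tert-butyl (1R,2R,4S)-2,4-dichloro-1-methyl-5-methylidenecyclohexane-1-carboxylate | C[C@]1(C(=O)OC(C)(C)C)CC(=C)[C@@H](Cl)C[C@H]1Cl | intermediate
24 | trimethylsilyl (1R,2R,4S)-2,4-dichloro-1-methyl-5-methylidenecyclohexane-1-carboxylate | C[C@]1(C(=O)O[Si](C)(C)C)CC(=C)[C@@H](Cl)C[C@H]1Cl | intermediate
25 | (1R,2R,4S)-2,4-dichloro-1-methyl-5-methylidenecyclohexane-1-carboxylic acid | C[C@]1(C(=O)O)CC(=C)[C@@H](Cl)C[C@H]1Cl | intermediate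
26 | (1R,2R,4S,5R)-5-(bromomethyl)-2,4-dichloro-1-methyl-6-oxabicyclo[3.2.1]octan-7-one | C[C@]1(C(=O)O2)C[C@]2(CBr)[C@@H](Cl)C[C@H]1Cl | intermediate
27 | chlorozinc (1R,2R,4S,5R)-5-(bromomethyl)-2,4,5-trichloro-1-methylcyclohexane-1-carboxylate | C[C@]1(C(=O)O[Zn]Cl)C[C@](Cl)(CBr)[C@@H](Cl)C[C@H]1Cl | intermediate
28 | (1S,2R,4S,5R)-5-(bromomethyl)-2,4,5-trichloro-1-methylcyclohexane-1-carbonyl chloride | C[C@]1(C(=O)Cl)C[C@](Cl)(CBr)[C@@H](Cl)C[C@H]1Cl | intermediate
29 | (1R,2R,4S,5R)-5-(bromomethyl)-2,4,5-trichloro-1-methylcyclohexane-1-carbaldehyde | C[C@]1(C=O)C[C@](Cl)(CBr)[C@@H](Cl)C[C@H]1Cl | intermediate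
30 | chloroform | ClC(Cl)Cl | starting material
31 | (1R,2S,4R,5R)-1-(bromomethyl)-1,2,4-trichloro-5-[(E)-2-chloroethenyl]-5-methylcyclohexane (violacene) | C[C@]1(/C=C/Cl)C[C@](Cl)(CBr)[C@@H](Cl)C[C@H]1Cl | target

Total step count: 15. Longest linear sequence: 15 steps, from 1 to 31.

Steps most likely to fail

Step 13 (exchange of the lactone oxygen for chloride). What may go wrong: reversible ionization at the tertiary centre with loss of configuration, E1 elimination, halogen scrambling across the bromonium ion, or reluctant heterolysis of the lactone so that forcing conditions degrade the material. The fallback sets out from 26 and comes back at 31; it moves the oxygen-to-chlorine exchange to the end, onto a tertiary alcohol that ionizes at low temperature and has no carboxyl group left to re-close. i-Bu2AlH (CH2Cl2, −78 °C) reduces the lactone to the lactol (1R,2R,4S,5R)-5-(bromomethyl)-2,4-dichloro-1-methyl-6-oxabicyclo[3.2.1]octan-7-ol F1 (mixture at C7). CrCl2/CHCl3 (THF, 65 °C) olefinates its open hydroxy aldehyde form to the tertiary bromohydrin (1R,2S,4R,5R)-1-(bromomethyl)-2,4-dichloro-5-[(E)-2-chloroethenyl]-5-methylcyclohexan-1-ol F2. HCl gas with ZnCl2 in CH2Cl2 at −20 °C then replaces the hydroxyl by chloride through the same bromine-bridged cation (the classical retentive substitution of β-bromo alcohols by hydrogen halides), giving 31.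

Step 4 (chlorinative methyl shift). What may go wrong: interception of the chloronium ion by the hydroxyl group (chloro epoxide formation and subsequent ring expansion), ene-type allylic chlorination, or a methyl migration too slow to compete.

Step 15 (chloro-olefination). What may go wrong: reductive 1,2-elimination of the vicinal bromide/chloride pair by divalent chromium, slow addition to the neopentyl aldehyde, or incomplete E selectivity. The fallback sets out from 29 and comes back at 31. Dimethyl (1-diazo-2-oxopropyl)phosphonate with K2CO3 in MeOH at 0 °C (Ohira–Bestmann homologation; the aldehyde has no α-hydrogen) gives the alkyne (1R,2S,4R,5R)-1-(bromomethyl)-1,2,4-trichloro-5-ethynyl-5-methylcyclohexane F3. Syn hydrozirconation with Cp2Zr(H)Cl (THF, rt) and chlorination of the (E)-alkenylzirconium species with NCS, with retention, gives 31.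

Further compounds
F1 | step 13 | (1R,2R,4S,5R)-5-(bromomethyl)-2,4-dichloro-1-methyl-6-oxabicyclo[3.2.1]octan-7-ol | C[C@]1(C(O)O2)C[C@]2(CBr)[C@@H](Cl)C[C@H]1Cl
F2 | step 13 | (1R,2S,4R,5R)-1-(bromomethyl)-2,4-dichloro-5-[(E)-2-chloroethenyl]-5-methylcyclohexan-1-ol | C[C@]1(/C=C/Cl)C[C@](O)(CBr)[C@@H](Cl)C[C@H]1Cl
F3 | step 15 | (1R,2S,4R,5R)-1-(bromomethyl)-1,2,4-trichloro-5-ethynyl-5-methylcyclohexane | C[C@]1(C#C)C[C@](Cl)(CBr)[C@@H](Cl)C[C@H]1Cl
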